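**A direct plan and its weak points**

A direct plan would start from 4-bromo-2-nitrobenzaldehyde A1 and convert A1 by Ramirez olefination into 4-bromo-1-(2,2-dibromovinyl)-2-nitrobenzene A2.
It would then reduce the nitro group of A2 with TiCl3, so that the nitroso arene closes the pyrrole ring at N1–C2 while one bromine shifts from C2 to C3, giving 2,3,6-tribromo-1H-indole A3, and would N-methylate A3 at the end.
The reductive ring closure would be its weakest step: ring formation and a 1,2-bromine shift would have to occur in one event for which no halogen precedent exists, so the closure would be left to chance (reduction to the aniline, arrest at the N-hydroxyindole, or loss of HBr to a 2-bromoindole would compete).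
The same step would carry the whole substitution pattern of the pyrrole ring: if the shift failed, C3 would stay without bromine and nothing upstream could be saved.
The final N-methylation would spend a full step on the most precious and least stable material (a light- and acid-sensitive 2,3-dibromo N–H indole) for one carbon atom that a starting material could carry from the beginning.

**Plan of the new route**

The retrosynthesis keeps the pyrrole ring and cuts the benzene ring: first C3a–C4 together with the C4=C5 and C6=C7 double bonds (acid cycloaromatisation of an open-chain bromo ether acetal), then C6–Br and C7–O (bromomethoxylation), then C7=C6 (Wittig), then the two ring bromines.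
The pyrrole ring with its N-methyl group is there from the start and the benzene ring arises last; no isolated compound before the target holds the bicyclic ring system.
The feature that allows this: N1(Me), C2(Br), C3(Br), C3a(H), C7a and C7 of the target are a 4,5-dibromo-2-formyl-1-methylpyrrole, whose bromines are placed by the formyl group and whose only free ring carbon is the future C3a.
C6 is the chain carbon β to the pyrrole ring, where a 2-alkenylpyrrole takes up electrophilic bromine; C4 to C7 then stand at the oxidation level of the benzene ring (one bromide, one ether, one acetal).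
No nitro reduction, no bromine migration and no N-alkylation of an indole occur.

Key step: step 4

Remark on the chemistry: the double-bond geometry of 6 and the configuration at the two stereocentres of 7 are of no consequence, since all are erased when the benzene ring forms; both compounds are carried as isomer mixtures.

**Route**

Step 1
Reactants: 1 1-methyl-1H-pyrrole-2-carbaldehyde
Product: 3 4,5-dibromo-1-methyl-1H-pyrrole-2-carbaldehyde, via 4-bromo-1-methyl-1H-pyrrole-2-carbaldehyde 2 (not isolated)
Conditions: NBS (2.1 equiv), DMF, 0 °C to rt, dark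
Reagents that add atoms: N-bromosuccinimide, O=C1CCC(=O)N1Br
Why: Electrophilic aromatic bromination, in which the 2-formyl group should send the first bromine to C4 (any 5-bromo isomer converges) and the second to C5 and leave the ring carbon next to the formyl group, the future C3a, free; no stereocentre is formed.

Step 2
Reactants: 3 4,5-dibromo-1-methyl-1H-pyrrole-2-carbaldehyde; 4 [2-(1,3-dioxolan-2-yl)ethyl]triphenylphosphonium bromide
Product: 6 2,3-dibromo-5-[(1Z)-3-(1,3-dioxolan-2-yl)prop-1-en-1-yl]-1-methyl-1H-pyrrole, via phosphorus ylide 5 (not isolated)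
Conditions: 4 (1.2 equiv), KN(SiMe3)2 (1.15 equiv), THF, 0 °C; then 3, −78 °C to rt
Reagents that add atoms: none
Why: Wittig olefination with a non-stabilised ylide, which should give mainly the Z alkene (the E isomer is equally usable); the ylide is formed completely before the aldehyde is added so that no amide base meets the bromopyrrole, and the ring C–Br bonds and the dioxolane should be inert to the ylide at low temperature.

Step 3
Reactants: 6 2,3-dibromo-5-[(1Z)-3-(1,3-dioxolan-2-yl)prop-1-en-1-yl]-1-methyl-1H-pyrrole
Product: 7 2,3-dibromo-5-[2-bromo-3-(1,3-dioxolan-2-yl)-1-methoxypropyl]-1-methyl-1H-pyrrole (racemic, both diastereomers)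
Conditions: NBS (1.05 equiv), NaHCO3, MeOH–CH2Cl2 (1:1), −40 to 0 °C, dark; crude product used directly
Reagents that add atoms: N-bromosuccinimide, O=C1CCC(=O)N1Br; methanol, CO
Why: Bromomethoxylation (co-halogenation) of a 2-alkenylpyrrole, in which bromine should add to the chain carbon remote from the ring (the future C6) because the cation at the carbon next to the ring is an azafulvenium ion that methanol captures; the two new stereocentres form without control and are both erased in step 4, and any product of capture by an acetal oxygen or of proton loss would be at the same oxidation level and converge there.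

Step 4
Reactants: 7 2,3-dibromo-5-[2-bromo-3-(1,3-dioxolan-2-yl)-1-methoxypropyl]-1-methyl-1H-pyrrole
Product: 10 2,3,6-tribromo-1-methyl-1H-indole, via E-bromoalkene acetal 8 (not isolated), via 4-(2-hydroxyethoxy)-4,5-dihydroindole 9 (not isolated)
Conditions: MeSO3H (5 equiv), CH2Cl2 (0.02 M), 0 °C to rt
Reagents that add atoms: none
Why: Acid-mediated cycloaromatisation of the Bradsher cyclodehydration type (closest known reaction type: acid cyclisation of 4-(pyrrol-2-yl)butanal acetals and their 4-oxygenated congeners to indoles), in which the pyrrol-2-ylmethyl ether should ionise first to an azafulvenium ion that loses the C6 proton to give bromoalkene 8, so that the bromine is vinylic before the acetal opens and cannot leave by β-elimination. The dioxolane should then open to an oxocarbenium ion at C4, which the only free ring carbon (the pyrrole β-carbon, future C3a) attacks to form the C3a–C4 bond and the six-membered ring, a 6-exo-trig closure with respect to the C=O+ bond with the pyrrole C=C bond inside the new ring, giving 9. Ionisation of the C4–O bond of 9 (a 3-pyrrolylmethyl cation) and loss of a C5 proton should complete the benzene ring, with aromatisation as the driving force. The Z isomer of 8 cannot reach C3a, but the two isomers should interconvert under the acid by reprotonation at C6 to the same azafulvenium ion and rotation about the C6–C7 bond, so both should drain into 10. The regiochemistry is fixed because C3a is the only unsubstituted ring carbon and ipso attack at the α-carbon is reversible; no stereocentre remains, and the two ring C–Br bonds and the vinylic C–Br bond should be inert to anhydrous MeSO3H at or below rt.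

**Compound list**

1 | 1-methyl-1H-pyrrole-2-carbaldehyde | Cn1cccc1C=O | starting material
2 | 4-bromo-1-methyl-1H-pyrrole-2-carbaldehyde | Cn1cc(Br)cc1C=O | intermediate
3 | 4,5-dibromo-1-methyl-1H-pyrrole-2-carbaldehyde | Cn1c(Br)c(Br)cc1C=O | intermediate
4 | [2-(1,3-dioxolan-2-yl)ethyl]triphenylphosphonium bromide | [Br-].C1COC(CC[P+](c2ccccc2)(c2ccccc2)c2ccccc2)O1 | starting material
5 | [2-(1,3-dioxolan-2-yl)ethylidene]triphenylphosphorane | C1COC(CC=P(c2ccccc2)(c2ccccc2)c2ccccc2)O1 | intermediate
6 | 2,3-dibromo-5-[(1Z)-3-(1,3-dioxolan-2-yl)prop-1-en-1-yl]-1-methyl-1H-pyrrole | Cn1c(Br)c(Br)cc1/C=C\CC1OCCO1 | intermediate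
7 | 2,3-dibromo-5-[2-bromo-3-(1,3-dioxolan-2-yl)-1-methoxypropyl]-1-methyl-1H-pyrrole (racemic mixture of both diastereomers, configuration not assigned) | Cn1c(Br)c(Br)cc1C(OC)C(Br)CC1OCCO1 | intermediate
8 | 2,3-dibromo-5-[(1E)-2-bromo-3-(1,3-dioxolan-2-yl)prop-1-en-1-yl]-1-methyl-1H-pyrrole | Cn1c(Br)c(Br)cc1/C=C(/Br)CC1OCCO1 | intermediate
9 | 2-[(2,3,6-tribromo-1-methyl-4,5-dihydro-1H-indol-4-yl)oxy]ethan-1-ol (racemic) | Cn1c(Br)c(Br)c2c1C=C(Br)CC2OCCO | intermediate
10 | 2,3,6-tribromo-1-methyl-1H-indole | Cn1c(Br)c(Br)c2ccc(Br)cc21 | target

**Step count**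

Total: 4 steps. Longest linear sequence: 4 steps.

**Steps most likely to fail, with fallbacks**

1. Step 4. The cyclisation may stall at the bromoalkene if the Z isomer does not equilibrate, the azafulvenium ion may oligomerise, bromide may ionise from C6 of a cyclised but not yet dehydrated intermediate, or the strong acid may cause loss or migration of a ring bromine. The fallback sets out from 3 and comes back to the route at 10; it closes the ring by π-acid hydroarylation of an alkyne instead of by a cationic cyclodehydration. A Horner–Wadsworth–Emmons reaction of 3 with methyl bromo[bis(2,2,2-trifluoroethoxy)phosphoryl]acetate (KOt-Bu, 18-crown-6, THF, −78 °C), a reagent type that places the ester cis to the aryl group, should give methyl (2E)-2-bromo-3-(4,5-dibromo-1-methyl-1H-pyrrol-2-yl)prop-2-enoate F1. Reduction with i-Bu2AlH should give (2E)-2-bromo-3-(4,5-dibromo-1-methyl-1H-pyrrol-2-yl)prop-2-en-1-ol F2, and oxidation with MnO2 should give (2E)-2-bromo-3-(4,5-dibromo-1-methyl-1H-pyrrol-2-yl)prop-2-enal F3. Homologation with the Ohira–Bestmann reagent (K2CO3, MeOH) should give 2,3-dibromo-5-[(1E)-2-bromobut-1-en-3-yn-1-yl]-1-methyl-1H-pyrrole F4, in which the alkyne is cis to the pyrrole. PtCl2 (5 mol %, toluene, 80 °C) should then close the benzene ring by 6-endo-dig hydroarylation of the alkyne by the free pyrrole β-carbon and give 10 without any leaving group on the chain and without strong acid.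

2. Step 3. Electrophilic bromine may substitute the free ring carbon (the future C3a) instead of adding to the alkene, which would block the ring closure, or a second bromination may follow. The fallback sets out from 3 and from ylide 5 of step 2 and comes back to the route at 8; it brings the C6 bromine in on the ylide carbon instead of by electrophilic addition. Ylide 5 would be brominated in the flask (Br2, THF, −78 °C) to [1-bromo-2-(1,3-dioxolan-2-yl)ethyl]triphenylphosphonium bromide F5 and deprotonated again with KN(SiMe3)2 to [1-bromo-2-(1,3-dioxolan-2-yl)ethylidene]triphenylphosphorane F6. A Wittig reaction of F6 with 3 should give the bromoalkene as a mixture of 8 and its isomer 2,3-dibromo-5-[(1Z)-2-bromo-3-(1,3-dioxolan-2-yl)prop-1-en-1-yl]-1-methyl-1H-pyrrole F7. The mixture would be taken to 10 under the conditions of step 4, where both isomers should converge.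

3. Step 2. The basic ylide or residual amide may attack the dibromopyrrole (bromine–metal exchange, or deprotonation at the free ring carbon followed by bromine migration), or the olefination of the vinylogous-amide aldehyde may be slow. The fallback sets out from 3 and comes back to the route at 7; it replaces the olefination by addition and elimination. The Grignard reagent [2-(1,3-dioxolan-2-yl)ethyl]magnesium bromide F8 (from 2-(2-bromoethyl)-1,3-dioxolane and Mg, THF) would add to 3 at −78 °C to give racemic 1-(4,5-dibromo-1-methyl-1H-pyrrol-2-yl)-3-(1,3-dioxolan-2-yl)propan-1-ol F9. MsCl and Et3N should convert F9 into 1-(4,5-dibromo-1-methyl-1H-pyrrol-2-yl)-3-(1,3-dioxolan-2-yl)propyl methanesulfonate F10, which should ionise and eliminate in the flask to the E alkene 2,3-dibromo-5-[(1E)-3-(1,3-dioxolan-2-yl)prop-1-en-1-yl]-1-methyl-1H-pyrrole F11. F11 would take the place of 6 in step 3 and give 7.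

**Further compounds**

F1 | step 4 | methyl (2E)-2-bromo-3-(4,5-dibromo-1-methyl-1H-pyrrol-2-yl)prop-2-enoate | COC(=O)/C(Br)=C\c1cc(Br)c(Br)n1C
F2 | step 4 | (2E)-2-bromo-3-(4,5-dibromo-1-methyl-1H-pyrrol-2-yl)prop-2-en-1-ol | OC/C(Br)=C\c1cc(Br)c(Br)n1C
F3 | step 4 | (2E)-2-bromo-3-(4,5-dibromo-1-methyl-1H-pyrrol-2-yl)prop-2-enal | O=C/C(Br)=C\c1cc(Br)c(Br)n1C
F4 | step 4 | 2,3-dibromo-5-[(1E)-2-bromobut-1-en-3-yn-1-yl]-1-methyl-1H-pyrrole | C#C/C(Br)=C\c1cc(Br)c(Br)n1C
F5 | step 3 | [1-bromo-2-(1,3-dioxolan-2-yl)ethyl]triphenylphosphonium bromide | [Br-].BrC(CC1OCCO1)[P+](c1ccccc1)(c1ccccc1)c1ccccc1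
F6 | step 3 | [1-bromo-2-(1,3-dioxolan-2-yl)ethylidene]triphenylphosphorane | BrC(CC1OCCO1)=P(c1ccccc1)(c1ccccc1)c1ccccc1
F7 | step 3 | 2,3-dibromo-5-[(1Z)-2-bromo-3-(1,3-dioxolan-2-yl)prop-1-en-1-yl]-1-methyl-1H-pyrrole | Cn1c(Br)c(Br)cc1/C=C(\Br)CC1OCCO1
F8 | step 2 | [2-(1,3-dioxolan-2-yl)ethyl]magnesium bromide | Br[Mg]CCC1OCCO1
F9 | step 2 | 1-(4,5-dibromo-1-methyl-1H-pyrrol-2-yl)-3-(1,3-dioxolan-2-yl)propan-1-ol (racemic) | Cn1c(Br)c(Br)cc1C(O)CCC1OCCO1
F10 | step 2 | 1-(4,5-dibromo-1-methyl-1H-pyrrol-2-yl)-3-(1,3-dioxolan-2-yl)propyl methanesulfonate (racemic) | Cn1c(Br)c(Br)cc1C(OS(C)(=O)=O)CCC1OCCO1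
F11 | step 2 | 2,3-dibromo-5-[(1E)-3-(1,3-dioxolan-2-yl)prop-1-en-1-yl]-1-methyl-1H-pyrrole | Cn1c(Br)c(Br)cc1/C=C/CC1OCCO1
A1 | direct plan | 4-bromo-2-nitrobenzaldehyde | O=Cc1ccc(Br)cc1[N+](=O)[O-]
A2 | direct plan | 4-bromo-1-(2,2-dibromovinyl)-2-nitrobenzene | BrC(Br)=Cc1ccc(Br)cc1[N+](=O)[O-]
A3 | direct plan | 2,3,6-tribromo-1H-indole | Brc1[nH]c2cc(Br)ccc2c1Br
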